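| flask | starting material | remark | time |
|---|---|---|---|
| larch | 0.10 M | the very flask that is asked about, followed so far |  |
| flask | 0.10 M |  | 1.5 h |

- larch (time / min: target / %, isomer of the product A / %): 1.33: 62.7, 3.0; 2.50: 79.7, 6.0; 4.00: 85.0, 3.9; 6.00: 86.8, 5.0; 10.0: 84.9, 6.0; 20.0: 87.4, 6.2

(scatter of a reading: 1 percentage point)

* the target standing at 1.5 h, as a percentage of the starting material charged
* the isomer of the product A standing at 1.5 h, as a percentage of the starting material charged

- the numbers in the tables scatter with a standard deviation of 1 percentage point
- a reading or a percentage of target counts all its forms, free or not

**Reading due.** At 1.5 h you will read the larch flask, already followed for 20.0 min. Reckon with what is left over, not with what is made. From 4.00 min on, the target readings average 86.0% and those of isomer of the product A 5.27%. The remainder, the share of the charge in neither, is therefore 8.70%.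

**My reckoning.** The target shows no trend beyond the scatter of 1 percentage point, so I hold the remainder steady and expect those two averages at 1.5 h. Leave the flask closed, stirred and at its temperature, the conditions under which these readings were taken.

**The forecast.** It gives target 85.5% (80% to 88.5%) and isomer of the product A 6.2% (4.5% to 10%), holding that “the simplest expectation is that the plateau holds”. Unlike my averages, its figures are shaded against a slow drift.

**The result.** The flask gives target 86.9% and isomer of the product A 5.89%, a remainder of 7.21% against the 8.70% read earlier.

    starting material ⇌ target (K = 2.20, k = 0.0170 s⁻¹)
    starting material ⇌ isomer of the product A (K = 2.40, k = 1.70 × 10⁻⁴ s⁻¹)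
    target ⇌ isomer of the product A (k = 0.00440 s⁻¹)
    target ⇌ isomer of the product B (K = 0.880, k = 0.00870 s⁻¹)
    crystals ⇌ target, rate k5*(cs5 - [target]) while solid is left; crystals form when [target] > cs5 (solubility = 5.40 mM, k = 0.150 s⁻¹)

**Low solubility.** The flask is under thermodynamic control, with a largest change of 0 points over the second half of the time, and at 1.50 h 81.5% of the charge stands as crystals, counted in target. In the run without the low solubility of target, conversion of starting material is 86.7% instead of 97.5%, the largest single effect on that conversion among those tried, though not the main reason for it.

**Longer flask.** For the neighbour left until 4.0 h, the remainder of 8.70% gives target and isomer of the product A together 91.3%. The computed neighbour holds target 86.9% and isomer of the product A 5.89%.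

All runs are simulated with constants of no real substance; scatter was added.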